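**Plan**
- Retrosynthesis (hydroazulene numbering): cut the C4–O ester bond, then the ring alkene C6=C7 (ring-closing metathesis), the C4–C5 bond (methallylation of an aldehyde), the C3–isopropyl bond (enol triflate coupling), and last the two cyclopentane bonds C1–C2 and C3a–C8a together.
- Enabling feature: C3 carries oxygen and lies between the C2 methylene and C3a, which bears the oxygenated C4. C2–C3(O)–C3a–C4(O) is thus a masked β-keto ester, i.e. a 3-siloxy-2-diazobut-3-enoate, while C1H2–C8a(CH3)(C8H2) is an isobutene-type alkene whose Markovnikov polarity matches it.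
- Forward: the five-membered ring arises first, by a gold-catalysed formal [3+2] cycloaddition of the enoldiazo ester onto 2-methylpenta-1,4-diene. The isopropyl and methallyl groups are then attached and the seven-membered ring is closed by metathesis.
- Stereochemistry: C8a comes from the chiral gold catalyst, the C4 carbinol from a chiral phosphoric acid methallylboration. This hydroxyl directs epoxidation of C3=C3a (C3–O); a SmI2 opening/reduction sets H-3a and re-forms the C4 carbinol.
- No protecting group is carried; the silyl group of the diazo reagent becomes the triflate handle for the isopropyl coupling.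

Key step: step 3

Remark: the SMILES is read as the (3R,3aR,4R,8aS) isomer, with trans ring fusion and with H-3a, the C3 hydroxyl and the C4 ester oxygen all on the face opposite the C8a methyl.

**Route**

Step 1
Reactants: 1 methyl acetoacetate
Product: 2 methyl 2-diazo-3-oxobutanoate
Conditions: 4-acetamidobenzenesulfonyl azide, Et3N, MeCN, 0 °C to rt
Reagents that add atoms: 4-acetamidobenzenesulfonyl azide, CC(=O)Nc1ccc(cc1)S(=O)(=O)N=[N+]=[N-]
Why: Regitz diazo transfer to the doubly activated methylene of a β-keto ester is the standard entry to 2-diazo-1,3-dicarbonyl compounds.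

Step 2
Reactants: 2 methyl 2-diazo-3-oxobutanoate
Product: 3 methyl 3-{[tert-butyl(dimethyl)silyl]oxy}-2-diazobut-3-enoate
Conditions: t-BuMe2SiOTf, Et3N, CH2Cl2, 0 °C
Reagents that add atoms: tert-butyldimethylsilyl trifluoromethanesulfonate, CC(C)(C)[Si](C)(C)OS(=O)(=O)C(F)(F)F
Why: O-silylation of the acetyl enolate with a silyl triflate and an amine base (silyl enol ether formation) gives the stable enoldiazo ester, the diazo group being inert under these conditions.

Step 3
Reactants: 3 methyl 3-{[tert-butyl(dimethyl)silyl]oxy}-2-diazobut-3-enoate; 4 2-methylpenta-1,4-diene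
Product: 5 methyl (5S)-2-{[tert-butyl(dimethyl)silyl]oxy}-5-methyl-5-(prop-2-en-1-yl)cyclopent-1-ene-1-carboxylate
Conditions: DTBM-SEGPHOS(AuCl)2 (2.5 mol %), AgSbF6 (5 mol %), 4 (5 equiv), CH2Cl2, −40 °C, slow addition of 3
Reagents that add atoms: none
Why: Proposed new method: loss of N2 from 3 at the cationic gold centre gives a gold enolcarbene whose unsubstituted vinyl CH2 terminus is the electrophilic site; the CH2 end of the 1,1-disubstituted alkene of 4 adds there (future C1–C2 bond), leaving a tertiary carbocation at the future C8a and a vinylgold at the future C3a, which collapse to the second C–C bond with release of the catalyst. The closest known reaction type is the formal [3+2] cycloaddition of enoldiazo and vinyldiazo esters with enol ethers, enecarbamates, indoles and allenes under dirhodium, copper or gold catalysis; the step extends it to an unactivated 1,1-dialkyl alkene, which is less nucleophilic but gives the same kind of stabilised (here tertiary) cation. The cyclopentene closes stepwise, the second bond by intramolecular capture of the cation by the gold-bearing vinyl carbon (a 5-endo-type collapse of the 1,5-zwitterion), so the overall mode is a (3+2) annulation of a 1,3-dipole equivalent across the alkene. The only new stereocentre, quaternary C8a, is formed in this ring closure next to the gold-bound carbon and is controlled by the chiral bisphosphine of the digold catalyst, the ligand hand being the one that leads to 5S. The step needs vinylogous attack in place of attack at the carbene carbon (cyclopropanation), which the cationic gold centre, the free CH2 terminus and the hindered carbene carbon favour; Markovnikov regiochemistry and the preference for the 1,1-disubstituted over the monosubstituted alkene of 4 follow from cation stability. Ring closure must outrun proton loss from the cation, which low temperature, the non-basic SbF6− counter-ion and the proximity of the vinylgold nucleophile support.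

Step 4
Reactants: 5 methyl (5S)-2-{[tert-butyl(dimethyl)silyl]oxy}-5-methyl-5-(prop-2-en-1-yl)cyclopent-1-ene-1-carboxylate
Product: 7 methyl (5S)-5-methyl-5-(prop-2-en-1-yl)-2-{[(trifluoromethyl)sulfonyl]oxy}cyclopent-1-ene-1-carboxylate, via caesium enolate 6 (not isolated)
Conditions: CsF, PhNTf2, DME, rt
Reagents that add atoms: N-phenylbis(trifluoromethanesulfonimide), O=S(=O)(N(c1ccccc1)S(=O)(=O)C(F)(F)F)C(F)(F)F
Why: Fluoride cleaves the labile O–Si bond of the β-keto ester silyl enol ether and the enolate released is O-sulfonylated in place (enol triflate formation), the quaternary centre being untouched.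

Step 5
Reactants: 7 methyl (5S)-5-methyl-5-(prop-2-en-1-yl)-2-{[(trifluoromethyl)sulfonyl]oxy}cyclopent-1-ene-1-carboxylate; 8 isopropylmagnesium chloride
Product: 9 methyl (5S)-5-methyl-2-(propan-2-yl)-5-(prop-2-en-1-yl)cyclopent-1-ene-1-carboxylate
Conditions: Fe(acac)3 (5 mol %), THF/NMP, −30 °C
Reagents that add atoms: none
Why: Iron-catalysed Kumada-type cross-coupling of β-carbomethoxy enol triflates with alkyl Grignard reagents is fast at low temperature, should outpace attack on the hindered ester, and fixes the isopropyl group on the future C3 with the double bond between the future C3 and C3a.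

Step 6
Reactants: 9 methyl (5S)-5-methyl-2-(propan-2-yl)-5-(prop-2-en-1-yl)cyclopent-1-ene-1-carboxylate
Product: 10 [(5S)-5-methyl-2-(propan-2-yl)-5-(prop-2-en-1-yl)cyclopent-1-en-1-yl]methanol
Conditions: i-Bu2AlH (2.5 equiv), CH2Cl2, −78 to 0 °C; aq. KNa tartrate
Reagents that add atoms: none
Why: Hydride reduction with i-Bu2AlH takes the conjugated ester in a 1,2 sense to the primary allylic alcohol and leaves the isolated terminal alkene alone.

Step 7
Reactants: 10 [(5S)-5-methyl-2-(propan-2-yl)-5-(prop-2-en-1-yl)cyclopent-1-en-1-yl]methanol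
Product: 11 (5S)-5-methyl-2-(propan-2-yl)-5-(prop-2-en-1-yl)cyclopent-1-ene-1-carbaldehyde
Conditions: Dess–Martin periodinane, CH2Cl2, 0 °C to rt
Reagents that add atoms: none
Why: Dess–Martin oxidation of the allylic alcohol stops at the α,β-unsaturated aldehyde under neutral conditions.

Step 8
Reactants: 11 (5S)-5-methyl-2-(propan-2-yl)-5-(prop-2-en-1-yl)cyclopent-1-ene-1-carbaldehyde; 12 4,4,5,5-tetramethyl-2-(2-methylprop-2-en-1-yl)-1,3,2-dioxaborolane
Product: 14 (1R)-3-methyl-1-[(5S)-5-methyl-2-(propan-2-yl)-5-(prop-2-en-1-yl)cyclopent-1-en-1-yl]but-3-en-1-ol, via O-pinacolboronate 13 (not isolated)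
Conditions: (R)-TRIP phosphoric acid (5 mol %), 4 Å MS, toluene, −30 °C to rt; aqueous work-up
Reagents that add atoms: none
Why: Chiral phosphoric acid catalysed allylboration runs through a closed six-membered chair transition state in which the catalyst shields one aldehyde face, so the catalyst hand that delivers allyl groups to the Re face of aryl and alkenyl aldehydes (taken as R) should set the (R)-carbinol by catalyst control, the remote quaternary centre having little influence.

Step 9
Reactants: 14 (1R)-3-methyl-1-[(5S)-5-methyl-2-(propan-2-yl)-5-(prop-2-en-1-yl)cyclopent-1-en-1-yl]but-3-en-1-ol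
Product: 15 (4R,8aS)-6,8a-dimethyl-3-(propan-2-yl)-1,2,4,5,8,8a-hexahydroazulen-4-ol
Conditions: second-generation Grubbs catalyst (H2IMes)(PCy3)Cl2Ru=CHPh (5 mol %), CH2Cl2 (0.005 M), 40 °C
Reagents that add atoms: none
Why: Ring-closing metathesis between the monosubstituted allyl and the 1,1-disubstituted methallyl alkene forms the trisubstituted C6=C7 alkene and the seven-membered ring with loss of ethene, the tetrasubstituted C3=C3a alkene being inert to the catalyst.

Step 10
Reactants: 15 (4R,8aS)-6,8a-dimethyl-3-(propan-2-yl)-1,2,4,5,8,8a-hexahydroazulen-4-ol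
Product: 16 (3R,3aS,4R,8aS)-3,3a-epoxy-6,8a-dimethyl-3-(propan-2-yl)-1,2,3,3a,4,5,8,8a-octahydroazulen-4-ol
Conditions: VO(acac)2 (5 mol %), t-BuOOH, CH2Cl2, 0 °C to rt
Reagents that add atoms: tert-butyl hydroperoxide, CC(C)(C)OO
Why: Vanadium-catalysed hydroxyl-directed epoxidation acts on the allylic, electron-rich C3=C3a alkene in preference to the homoallylic C6=C7 alkene and delivers oxygen to the face of the C4 hydroxyl, which is also the face opposite the C8a methyl, so the C3–O stereocentre is relayed from C4 with matched steric bias.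

Step 11
Reactants: 16 (3R,3aS,4R,8aS)-3,3a-epoxy-6,8a-dimethyl-3-(propan-2-yl)-1,2,3,3a,4,5,8,8a-octahydroazulen-4-ol
Product: 17 (3R,3aR,8aS)-3,3a-epoxy-6,8a-dimethyl-3-(propan-2-yl)-2,3,3a,5,8,8a-hexahydroazulen-4(1H)-one
Conditions: Dess–Martin periodinane, pyridine, CH2Cl2, 0 °C
Reagents that add atoms: none
Why: Buffered Dess–Martin oxidation converts the hindered epoxy alcohol into the α,β-epoxy ketone without base-induced migration of the β,γ-alkene or opening of the epoxide.

Step 12
Reactants: 17 (3R,3aR,8aS)-3,3a-epoxy-6,8a-dimethyl-3-(propan-2-yl)-2,3,3a,5,8,8a-hexahydroazulen-4(1H)-one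
Product: 19 (3R,3aR,4R,8aS)-6,8a-dimethyl-3-(propan-2-yl)-1,2,3,3a,4,5,8,8a-octahydroazulene-3,4-diol, via β-hydroxy ketone 18 (not isolated)
Conditions: SmI2 (6 equiv), THF/MeOH (4:1), −78 °C, then 0 °C
Reagents that add atoms: none
Why: Reductive epoxy-ketone opening by SmI2 cleaves the Cα–O bond through the ketyl to leave the C3 alkoxide and a samarium enolate, which should be protonated by samarium-bound methanol on the alkoxide face, anti to the C8a methyl and the C3 isopropyl group (trans ring fusion); the β-hydroxy ketone is then reduced further by electron transfer within a samarium chelate to the C3 oxygen, which should give the equatorial C4 carbinol syn to that oxygen.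

Step 13
Reactants: 19 (3R,3aR,4R,8aS)-6,8a-dimethyl-3-(propan-2-yl)-1,2,3,3a,4,5,8,8a-octahydroazulene-3,4-diol; 20 3,4-dimethoxybenzoyl chloride
Product: 21 (3R,3aR,4R,8aS)-3-hydroxy-6,8a-dimethyl-3-(propan-2-yl)-1,2,3,3a,4,5,8,8a-octahydroazulen-4-yl 3,4-dimethoxybenzoate
Conditions: Et3N, DMAP (cat.), CH2Cl2, 0 °C to rt
Reagents that add atoms: none
Why: DMAP-catalysed acylation distinguishes the secondary C4 hydroxyl from the hindered tertiary C3 hydroxyl, so the acid chloride esterifies C4 only and with retention.

**Compound list**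

1 | methyl acetoacetate | COC(=O)CC(C)=O | starting material
2 | methyl 2-diazo-3-oxobutanoate | COC(=O)C(=[N+]=[N-])C(C)=O | intermediate
3 | methyl 3-{[tert-butyl(dimethyl)silyl]oxy}-2-diazobut-3-enoate | COC(=O)C(=[N+]=[N-])C(=C)O[Si](C)(C)C(C)(C)C | intermediate
4 | 2-methylpenta-1,4-diene | C=C(C)CC=C | starting material
5 | methyl (5S)-2-{[tert-butyl(dimethyl)silyl]oxy}-5-methyl-5-(prop-2-en-1-yl)cyclopent-1-ene-1-carboxylate | COC(=O)C1=C(O[Si](C)(C)C(C)(C)C)CC[C@@]1(C)CC=C | intermediate
6 | caesium (3S)-2-(methoxycarbonyl)-3-methyl-3-(prop-2-en-1-yl)cyclopent-1-en-1-olate (not isolated) | COC(=O)C1=C([O-])CC[C@@]1(C)CC=C.[Cs+] | intermediate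
7 | methyl (5S)-5-methyl-5-(prop-2-en-1-yl)-2-{[(trifluoromethyl)sulfonyl]oxy}cyclopent-1-ene-1-carboxylate | COC(=O)C1=C(OS(=O)(=O)C(F)(F)F)CC[C@@]1(C)CC=C | intermediate
8 | isopropylmagnesium chloride | CC(C)[Mg]Cl | starting material
9 | methyl (5S)-5-methyl-2-(propan-2-yl)-5-(prop-2-en-1-yl)cyclopent-1-ene-1-carboxylate | COC(=O)C1=C(C(C)C)CC[C@@]1(C)CC=C | intermediate
10 | [(5S)-5-methyl-2-(propan-2-yl)-5-(prop-2-en-1-yl)cyclopent-1-en-1-yl]methanol | OCC1=C(C(C)C)CC[C@@]1(C)CC=C | intermediate
11 | (5S)-5-methyl-2-(propan-2-yl)-5-(prop-2-en-1-yl)cyclopent-1-ene-1-carbaldehyde | O=CC1=C(C(C)C)CC[C@@]1(C)CC=C | intermediate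
12 | 4,4,5,5-tetramethyl-2-(2-methylprop-2-en-1-yl)-1,3,2-dioxaborolane | CC(=C)CB1OC(C)(C)C(C)(C)O1 | starting material
13 | 4,4,5,5-tetramethyl-2-{(1R)-3-methyl-1-[(5S)-5-methyl-2-(propan-2-yl)-5-(prop-2-en-1-yl)cyclopent-1-en-1-yl]but-3-en-1-yloxy}-1,3,2-dioxaborolane (not isolated) | CC1(C)OB(O[C@H](CC(C)=C)C2=C(C(C)C)CC[C@@]2(C)CC=C)OC1(C)C | intermediate
14 | (1R)-3-methyl-1-[(5S)-5-methyl-2-(propan-2-yl)-5-(prop-2-en-1-yl)cyclopent-1-en-1-yl]but-3-en-1-ol | O[C@H](CC(C)=C)C1=C(C(C)C)CC[C@@]1(C)CC=C | intermediate
15 | (4R,8aS)-6,8a-dimethyl-3-(propan-2-yl)-1,2,4,5,8,8a-hexahydroazulen-4-ol | O[C@@H]1CC(C)=CC[C@]2(C)CCC(C(C)C)=C12 | intermediate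
16 | (3R,3aS,4R,8aS)-3,3a-epoxy-6,8a-dimethyl-3-(propan-2-yl)-1,2,3,3a,4,5,8,8a-octahydroazulen-4-ol | O[C@@H]1CC(C)=CC[C@]2(C)CC[C@]3(C(C)C)O[C@]123 | intermediate
17 | (3R,3aR,8aS)-3,3a-epoxy-6,8a-dimethyl-3-(propan-2-yl)-2,3,3a,5,8,8a-hexahydroazulen-4(1H)-one | O=C1CC(C)=CC[C@]2(C)CC[C@]3(C(C)C)O[C@]123 | intermediate
18 | (3R,3aS,8aS)-3-hydroxy-6,8a-dimethyl-3-(propan-2-yl)-2,3,3a,5,8,8a-hexahydroazulen-4(1H)-one (not isolated) | O=C1CC(C)=CC[C@]2(C)CC[C@@](O)(C(C)C)[C@@H]12 | intermediate
19 | (3R,3aR,4R,8aS)-6,8a-dimethyl-3-(propan-2-yl)-1,2,3,3a,4,5,8,8a-octahydroazulene-3,4-diol | O[C@@H]1CC(C)=CC[C@]2(C)CC[C@@](O)(C(C)C)[C@@H]12 | intermediate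
20 | 3,4-dimethoxybenzoyl chloride | COc1ccc(C(Cl)=O)cc1OC | starting material
21 | (3R,3aR,4R,8aS)-3-hydroxy-6,8a-dimethyl-3-(propan-2-yl)-1,2,3,3a,4,5,8,8a-octahydroazulen-4-yl 3,4-dimethoxybenzoate | COc1ccc(C(=O)O[C@@H]2CC(C)=CC[C@]3(C)CC[C@@](O)(C(C)C)[C@@H]23)cc1OC | target

**Step count and risks**

Total steps: 13. Longest linear sequence: 13 steps (1 to 21).

Step 3 (Proposed new method). The gold carbene may be attacked at the carbene carbon (cyclopropanation) instead of the vinylogous carbon. The tertiary cation may lose a proton before ring closure, and facial discrimination at the quaternary centre may be low. The fallback uses known chemistry and takes the quaternary centre from a bought stereocentre; it sets out from 1 and comes back at 7. The dianion of 1 (NaH, then n-BuLi, THF, 0 °C) is alkylated at its terminal carbon with (4S)-5-iodo-4-methylpent-1-ene F1, made from commercial (2S)-2-methylpent-4-en-1-ol with I2, PPh3 and imidazole. This gives methyl (6R)-6-methyl-3-oxonon-8-enoate F2. Diazo transfer (4-acetamidobenzenesulfonyl azide, Et3N, MeCN) gives methyl (6R)-2-diazo-6-methyl-3-oxonon-8-enoate F3. Rh2(OAc)4 in CH2Cl2 then effects 1,5-insertion of the carbenoid into the tertiary C–H bond with retention, which closes the C3a–C8a bond and gives methyl (2S)-2-methyl-5-oxo-2-(prop-2-en-1-yl)cyclopentane-1-carboxylate F4. NaH and PhNTf2 in THF convert F4 into enol triflate 7.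

Step 12. The samarium enolate may be protonated on the wrong face (cis ring fusion), the aldolate may open by retro-aldol cleavage, or the electron-transfer reduction may set the C4 carbinol on the wrong face. The fallback leaves the C4 carbinol of step 8 untouched; it sets out from 16 and comes back at 19 and makes no new compound (F0). The trivalent titanium reagent Cp2TiCl, made in the flask from Cp2TiCl2 and Mn dust in THF, opens the epoxy alcohol 16 homolytically at C3a with the oxygen kept on C3. Hydrogen-atom transfer from H2O bound to titanium, or from 1,4-cyclohexadiene, then gives the 1,3-diol 19 directly, on the face away from the C8a methyl and the isopropyl group.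

Step 8. Addition to the hindered tetrasubstituted enal may be sluggish, and the uncatalysed background allylboration would erode facial control. The fallback separates bond formation from stereocontrol; it sets out from 11 and comes back at 14. 2-Methylallylmagnesium chloride adds to 11 (THF, −78 °C) without stereocontrol to give 3-methyl-1-[(5S)-5-methyl-2-(propan-2-yl)-5-(prop-2-en-1-yl)cyclopent-1-en-1-yl]but-3-en-1-ol as both carbinol epimers F5. Dess–Martin oxidation gives 3-methyl-1-[(5S)-5-methyl-2-(propan-2-yl)-5-(prop-2-en-1-yl)cyclopent-1-en-1-yl]but-3-en-1-one F6. Corey–Bakshi–Shibata reduction with the (S)-methyl oxazaborolidine and catecholborane (toluene, −78 °C) then returns the (R)-carbinol 14.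

Further compounds
F1 | step 3 | (4S)-5-iodo-4-methylpent-1-ene | C=CC[C@H](C)CI
F2 | step 3 | methyl (6R)-6-methyl-3-oxonon-8-enoate | C=CC[C@H](C)CCC(=O)CC(=O)OC
F3 | step 3 | methyl (6R)-2-diazo-6-methyl-3-oxonon-8-enoate | C=CC[C@H](C)CCC(=O)C(=[N+]=[N-])C(=O)OC
F4 | step 3 | methyl (2S)-2-methyl-5-oxo-2-(prop-2-en-1-yl)cyclopentane-1-carboxylate | COC(=O)C1C(=O)CC[C@@]1(C)CC=C
F0 | step 12 | none | none
F5 | step 8 | 3-methyl-1-[(5S)-5-methyl-2-(propan-2-yl)-5-(prop-2-en-1-yl)cyclopent-1-en-1-yl]but-3-en-1-ol (both carbinol epimers) | OC(CC(C)=C)C1=C(C(C)C)CC[C@@]1(C)CC=C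
F6 | step 8 | 3-methyl-1-[(5S)-5-methyl-2-(propan-2-yl)-5-(prop-2-en-1-yl)cyclopent-1-en-1-yl]but-3-en-1-one | O=C(CC(C)=C)C1=C(C(C)C)CC[C@@]1(C)CC=C
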